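**Retrosynthetic overview**

1. The 3-phenylpropanoate is made last by Mitsunobu inversion of a C9 allylic alcohol, and the (Z)-ylidene butenolide by Sonogashira coupling–lactonization of a terminal alkyne; both sit on a 2-methylcyclohex-2-enone spiro-fused to the cyclopentane (spiro[4.5]decane numbering: C1 side chain, C4 methyl, C5 spiro, C6H2, C7=C8(CH3), C9–O, C10H2).
2. Key disconnection: C5–C10 and C8–C9. One anionic [4+2] annulation (double Michael addition) joins the α'-enolate of a cyclopentyl (E)-propenyl ketone to phenyl vinyl sulfone and closes the six-membered ring on the ready-made five-membered ring.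
3. The feature that allows this: in the cyclohexene ring C5 and the methyl-bearing C8 are 1,4-related through C6–C7, so C5–C6–C7–C8(CH3) is the α'-carbon/carbonyl/α/β array of an enone, and C9(O)–C10(H2) is an adjacent two-carbon Michael acceptor. The C6 oxygen (as enol triflate) and the C9 sulfone are traceless handles: the first becomes H, the second C=O.
4. Stereochemistry: C1 and C4 are bought with nepetalactone; the side-chain CH(CH3) centre is set by hydrogenation; C5 is relayed from C1 in the key step; C9 is set by substrate-controlled reduction and inversion.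
5. Ring order: cyclopentane (bought) → cyclohexene (key step) → butenolide.

Key step: step 4

Assumption: (4aS,7S,7aR)-nepetalactone, the main constituent of commercial catnip oil, is taken as a purchasable, enantiopure starting material.

**Step 1**
Reactants: 1 (4aS,7S,7aR)-nepetalactone
Product: 2 (4S,4aR,7S,7aR)-4,7-dimethylhexahydrocyclopenta[c]pyran-1(3H)-one (dihydronepetalactone)
Conditions: H2 (1 atm), Pd/C, EtOAc, rt
Reagents that add atoms: none
Why: Heterogeneous syn-hydrogenation of the enol-ether C3=C4 bond should occur on the convex face of the cis-fused bicycle (the face of H-4a and H-7a), which sets C4 as S, the future side-chain CH(CH3) centre.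

**Step 2**
Reactants: 2 dihydronepetalactone; 3 (E)-1-bromoprop-1-ene
Product: 5 (2E)-1-[(1R,2R,5S)-2-[(2S)-1-hydroxypropan-2-yl]-5-methylcyclopentyl]but-2-en-1-one, via (E)-prop-1-enyllithium 4 (not isolated)
Conditions: 3, t-BuLi (2 equiv), Et2O, −78 °C; then 2, THF, −78 °C; then H2O
Reagents that add atoms: none
Why: Halogen–lithium exchange keeps the alkene geometry, and 1,2-addition of the alkenyllithium to the δ-lactone should stop at the lithium lactolate at −78 °C, so that work-up gives the ring-opened δ-hydroxy enone (acylation of an organolithium by a lactone); no stereocentre is formed.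

**Step 3**
Reactants: 5 hydroxy enone
Product: 6 (2E)-1-[(1R,2R,5S)-2-[(2S)-1-(tert-butyldimethylsilyloxy)propan-2-yl]-5-methylcyclopentyl]but-2-en-1-one
Conditions: TBSCl, imidazole, DMF, rt
Reagents that add atoms: tert-butyldimethylsilyl chloride, CC(C)(C)[Si](C)(C)Cl
Why: Silylation of the primary alcohol traps the open-chain form, removes the acidic OH before enolate chemistry and makes the C1 side chain bulkier for the facial control of step 4.

**Step 4**
Reactants: 6 silyl ether enone; 7 phenyl vinyl sulfone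
Product: 11 (1R,4S,5R)-1-[(2S)-1-(tert-butyldimethylsilyloxy)propan-2-yl]-4,8-dimethyl-9-(phenylsulfonyl)spiro[4.5]dec-6-en-6-yl trifluoromethanesulfonate (epimer mixture at C8 and C9), via lithium dienolate 8 (not isolated), via sulfonyl carbanion 9 (not isolated), via cyclized lithium enolate 10 (not isolated)
Conditions: LiN(i-Pr)2, THF, −78 °C; 7, −78 to −20 °C; PhNTf2, −20 °C to rt; then H2O
Reagents that add atoms: N-phenylbis(trifluoromethanesulfonimide), O=S(=O)(N(c1ccccc1)S(=O)(=O)C(F)(F)F)C(F)(F)F
Why: Kinetic deprotonation at the α'-methine gives the cross-conjugated dienolate 8, whose α'-carbon (C5) adds to the CH2 of the vinyl sulfone (first Michael addition, bond C5–C10) to give carbanion 9; this closes the six-membered ring by conjugate addition to the β-carbon of the propenyl ketone (bond C8–C9, a 6-endo-trig Michael closure, since attack on the carbonyl would give a four-membered ring), and the regiodefined enolate 10 is trapped on oxygen as the triflate. The closest known reaction type is the double Michael (Michael–Michael ring closure, anionic [4+2]) annulation of α'-enolates of enones with acrylates, vinyl sulfones or nitroalkenes, followed by enolate O-sulfonylation. The spiro centre C5 is set in the first addition, which has an open transition state and forms a bond at one carbon only, so the enolate geometry does not matter: C5 is flanked by C1, which carries the branched CH(CH3)CH2OTBS group on one face, and by C4, which carries only a methyl on the other, so the acceptor should enter anti to the side chain and syn to the C4 methyl, as the target requires. The centres formed at C8 and C9 need no control because both become sp2 in step 6. The step needs α' rather than γ deprotonation (kinetic amide base at −78 °C), C- rather than O-attack and 1,4-closure; the C9–H next to the sulfone is less acidic than the ketone, so enolate 10 should persist and the triflation fixes the double bond at C6=C7.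

**Step 5**
Reactants: 11 enol triflate
Product: 12 tert-butyldimethyl{(2S)-2-[(1R,4S,5S)-4,8-dimethyl-9-(phenylsulfonyl)spiro[4.5]dec-6-en-1-yl]propoxy}silane (epimer mixture at C8 and C9)
Conditions: Pd(OAc)2 (5 mol%), PPh3, HCO2H, Bu3N, DMF, 60 °C
Reagents that add atoms: none
Why: Palladium-catalysed formate reduction of the enol triflate (oxidative addition, formate-to-hydride exchange with loss of CO2, reductive elimination) replaces C6–O by C6–H without moving the C6=C7 bond; the sulfone and silyl ether are inert.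

**Step 6**
Reactants: 12 alkenyl sulfone
Product: 15 (1R,4S,5S)-1-[(2S)-1-(tert-butyldimethylsilyloxy)propan-2-yl]-4,8-dimethylspiro[4.5]dec-7-en-9-one, via lithiated sulfone 13 (not isolated), via deconjugated enone 14 (not isolated)
Conditions: n-BuLi, THF, −78 °C; Me3SiOOSiMe3, −78 °C to rt; then DBU (cat.), rt
Reagents that add atoms: bis(trimethylsilyl) peroxide, C[Si](C)(C)OO[Si](C)(C)C
Why: Oxidative desulfonylation: oxygen transfer from the silyl peroxide to carbanion 13 and loss of sulfinate give the C9 ketone 14, and base then moves the β,γ double bond into conjugation (only C8–H can be lost because C5 is quaternary), which erases the C8 centre and gives the 2-methylcyclohex-2-enone.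

**Step 7**
Reactants: 15 silyl ether enone
Product: 16 (1R,4S,5S)-1-[(2S)-1-hydroxypropan-2-yl]-4,8-dimethylspiro[4.5]dec-7-en-9-one
Conditions: Bu4NF, THF, 0 °C to rt
Reagents that add atoms: none
Why: Fluoride-mediated desilylation frees the primary alcohol; the enone has no group that fluoride attacks.

**Step 8**
Reactants: 16 hydroxy enone
Product: 17 (2S)-2-[(1R,4S,5S)-4,8-dimethyl-9-oxospiro[4.5]dec-7-en-1-yl]propanal
Conditions: Dess–Martin periodinane, CH2Cl2, 0 °C to rt
Reagents that add atoms: none
Why: Dess–Martin oxidation gives the aldehyde under non-basic conditions, so the α-stereocentre should not epimerize.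

**Step 9**
Reactants: 17 aldehyde
Product: 18 (1R,4S,5S)-1-[(2S)-but-3-yn-2-yl]-4,8-dimethylspiro[4.5]dec-7-en-9-one
Conditions: dimethyl (1-diazo-2-oxopropyl)phosphonate, K2CO3, MeOH, 0 °C to rt
Reagents that add atoms: dimethyl (1-diazo-2-oxopropyl)phosphonate, COP(=O)(OC)C(=[N+]=[N-])C(C)=O
Why: Seyferth–Gilbert homologation in its Ohira–Bestmann form adds one carbon and gives the terminal alkyne under carbonate conditions mild enough to leave the α-stereocentre and the enone untouched.

**Step 10**
Reactants: 18 alkynyl enone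
Product: 19 (1R,4S,5S,9R)-1-[(2S)-but-3-yn-2-yl]-4,8-dimethylspiro[4.5]dec-7-en-9-ol
Conditions: i-Bu2AlH, CH2Cl2, −78 °C; then H2O
Reagents that add atoms: none
Why: 1,2-Reduction of the enone by the bulky aluminium hydride should occur on the face of C9=O turned toward C1 (only its hydrogen points there), because the other face is covered by the C4 methyl leaning over C10/C9; this should give the (9R)-alcohol, the epimer that step 14 inverts.

**Step 11**
Reactants: 20 prop-2-yn-1-ol
Product: 22 (2Z)-3-iodo-2-methylprop-2-en-1-ol, via alkenylmagnesium alkoxide 21 (not isolated)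
Conditions: MeMgBr (2.3 equiv), CuI (10 mol%), THF, −10 °C to rt; then I2, −10 °C; then H2O
Reagents that add atoms: methylmagnesium bromide, C[Mg]Br; iodine, II
Why: Alkoxide-directed, copper-catalysed anti-carbomagnesiation puts CH3 on C2 and magnesium on C3 cis to the CH2O group, and iodinolysis with retention gives the (Z)-alkenyl iodide.

**Step 12**
Reactants: 22 (Z)-iodo alcohol
Product: 24 (2Z)-3-iodo-2-methylprop-2-enoic acid, via (2Z)-3-iodo-2-methylprop-2-enal 23 (not isolated)
Conditions: TEMPO (cat.), NaClO2, NaOCl (cat.), MeCN/phosphate buffer (pH 6.7), 35 °C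
Reagents that add atoms: sodium chlorite, [Na+].[O-]Cl=O
Why: Oxoammonium oxidation to the aldehyde and in situ chlorite (Pinnick-type) oxidation give the acid without touching the alkenyl iodide or its Z geometry.

**Step 13**
Reactants: 19 alkynyl alcohol; 24 (Z)-iodo acid
Product: 26 (5Z)-5-[(2S)-2-[(1R,4S,5S,9R)-9-hydroxy-4,8-dimethylspiro[4.5]dec-7-en-1-yl]propylidene]-3-methylfuran-2(5H)-one, via enynoic acid 25 (not isolated)
Conditions: Pd(PPh3)4 (5 mol%), CuI (10 mol%), Et3N, MeCN, rt
Reagents that add atoms: none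
Why: Sonogashira coupling gives the (Z)-enynoic acid, whose carboxylate adds anti across the metal-activated triple bond in a 5-exo-dig closure, which should give the (Z)-γ-ylidene butenolide; the free allylic alcohol is inert, and no allylic ester is yet present that zerovalent palladium could ionize.

**Step 14**
Reactants: 26 butenolide alcohol; 27 3-phenylpropanoic acid
Product: 28 (1R,4S,5S,9S)-4,8-dimethyl-1-[(2S)-1-[(2Z)-4-methyl-5-oxofuran-2(5H)-ylidene]propan-2-yl]spiro[4.5]dec-7-en-9-yl 3-phenylpropanoate (CNP0260277.1)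
Conditions: PPh3, DIAD, THF, 0 °C to rt
Reagents that add atoms: none
Why: Mitsunobu esterification: the C9 hydroxyl is activated by the phosphine–azodicarboxylate pair and displaced by the carboxylate with inversion (SN2), which turns (9R) into the (9S) ester of the target; the C8 methyl on the trisubstituted alkene should disfavour SN2' attack.

**Compound list**

1 | (4aS,7S,7aR)-nepetalactone | O=C1OC=C(C)[C@H]2CC[C@H](C)[C@@H]12 | starting material
2 | (4S,4aR,7S,7aR)-dihydronepetalactone | O=C1OC[C@@H](C)[C@H]2CC[C@H](C)[C@@H]12 | intermediate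
3 | (E)-1-bromoprop-1-ene | C/C=C/Br | starting material
4 | (E)-prop-1-enyllithium | C/C=C/[Li] | intermediate
5 | (2E)-1-[(1R,2R,5S)-2-[(2S)-1-hydroxypropan-2-yl]-5-methylcyclopentyl]but-2-en-1-one | OC[C@@H](C)[C@H]2CC[C@H](C)[C@H]2C(=O)/C=C/C | intermediate
6 | (2E)-1-[(1R,2R,5S)-2-[(2S)-1-(tert-butyldimethylsilyloxy)propan-2-yl]-5-methylcyclopentyl]but-2-en-1-one | CC(C)(C)[Si](C)(C)OC[C@@H](C)[C@H]2CC[C@H](C)[C@H]2C(=O)/C=C/C | intermediate
7 | phenyl vinyl sulfone | C=CS(=O)(=O)c1ccccc1 | starting material
8 | lithium dienolate of 6 (exocyclic enolate at the cyclopentane, enolate geometry open) | CC(C)(C)[Si](C)(C)OC[C@@H](C)[C@H]1CC[C@H](C)C1=C(O[Li])/C=C/C | intermediate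
9 | α-sulfonyl carbanion from the first Michael addition (new CH2 anti to the side chain) | CC(C)(C)[Si](C)(C)OC[C@@H](C)[C@H]2CC[C@H](C)[C@@]2(CC([Li])S(=O)(=O)c3ccccc3)C(=O)/C=C/C | intermediate
10 | cyclized lithium enolate (spiro[4.5]dec-6-en-6-olate, C8/C9 mixture) | CC(C)(C)[Si](C)(C)OC[C@@H](C)[C@H]2CC[C@H](C)[C@@]23C(O[Li])=CC(C)C(S(=O)(=O)c4ccccc4)C3 | intermediate
11 | (1R,4S,5R)-1-[(2S)-1-(tert-butyldimethylsilyloxy)propan-2-yl]-4,8-dimethyl-9-(phenylsulfonyl)spiro[4.5]dec-6-en-6-yl trifluoromethanesulfonate (C8/C9 mixture) | CC(C)(C)[Si](C)(C)OC[C@@H](C)[C@H]2CC[C@H](C)[C@@]23C(OS(=O)(=O)C(F)(F)F)=CC(C)C(S(=O)(=O)c4ccccc4)C3 | intermediate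
12 | tert-butyldimethyl{(2S)-2-[(1R,4S,5S)-4,8-dimethyl-9-(phenylsulfonyl)spiro[4.5]dec-6-en-1-yl]propoxy}silane (C8/C9 mixture) | CC(C)(C)[Si](C)(C)OC[C@@H](C)[C@H]2CC[C@H](C)[C@@]23C=CC(C)C(S(=O)(=O)c4ccccc4)C3 | intermediate
13 | 9-lithio derivative of 12 | CC(C)(C)[Si](C)(C)OC[C@@H](C)[C@H]2CC[C@H](C)[C@@]23C=CC(C)C([Li])(S(=O)(=O)c4ccccc4)C3 | intermediate
14 | (1R,4S,5S)-1-[(2S)-1-(tert-butyldimethylsilyloxy)propan-2-yl]-4,8-dimethylspiro[4.5]dec-6-en-9-one (C8 mixture) | CC(C)(C)[Si](C)(C)OC[C@@H](C)[C@H]2CC[C@H](C)[C@@]23C=CC(C)C(=O)C3 | intermediate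
15 | (1R,4S,5S)-1-[(2S)-1-(tert-butyldimethylsilyloxy)propan-2-yl]-4,8-dimethylspiro[4.5]dec-7-en-9-one | CC(C)(C)[Si](C)(C)OC[C@@H](C)[C@H]2CC[C@H](C)[C@@]23CC=C(C)C(=O)C3 | intermediate
16 | (1R,4S,5S)-1-[(2S)-1-hydroxypropan-2-yl]-4,8-dimethylspiro[4.5]dec-7-en-9-one | OC[C@@H](C)[C@H]2CC[C@H](C)[C@@]23CC=C(C)C(=O)C3 | intermediate
17 | (2S)-2-[(1R,4S,5S)-4,8-dimethyl-9-oxospiro[4.5]dec-7-en-1-yl]propanal | O=C[C@@H](C)[C@H]2CC[C@H](C)[C@@]23CC=C(C)C(=O)C3 | intermediate
18 | (1R,4S,5S)-1-[(2S)-but-3-yn-2-yl]-4,8-dimethylspiro[4.5]dec-7-en-9-one | C#C[C@@H](C)[C@H]2CC[C@H](C)[C@@]23CC=C(C)C(=O)C3 | intermediate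
19 | (1R,4S,5S,9R)-1-[(2S)-but-3-yn-2-yl]-4,8-dimethylspiro[4.5]dec-7-en-9-ol | C#C[C@@H](C)[C@H]2CC[C@H](C)[C@@]23CC=C(C)[C@H](O)C3 | intermediate
20 | prop-2-yn-1-ol | C#CCO | starting material
21 | (Z)-3-(bromomagnesio)-2-methylprop-2-en-1-olate, bromomagnesium salt | Br[Mg]/C=C(/C)CO[Mg]Br | intermediate
22 | (2Z)-3-iodo-2-methylprop-2-en-1-ol | I/C=C(/C)CO | intermediate
23 | (2Z)-3-iodo-2-methylprop-2-enal | I/C=C(/C)C=O | intermediate
24 | (2Z)-3-iodo-2-methylprop-2-enoic acid | I/C=C(/C)C(=O)O | intermediate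
25 | (2Z,6S)-6-[(1R,4S,5S,9R)-9-hydroxy-4,8-dimethylspiro[4.5]dec-7-en-1-yl]-2-methylhept-2-en-4-ynoic acid | C(#C[C@@H](C)[C@H]2CC[C@H](C)[C@@]23CC=C(C)[C@H](O)C3)/C=C(/C)C(=O)O | intermediate
26 | (5Z)-5-[(2S)-2-[(1R,4S,5S,9R)-9-hydroxy-4,8-dimethylspiro[4.5]dec-7-en-1-yl]propylidene]-3-methylfuran-2(5H)-one | CC1=C/C(=C/[C@@H](C)[C@H]2CC[C@H](C)[C@@]23CC=C(C)[C@H](O)C3)OC1=O | intermediate
27 | 3-phenylpropanoic acid | OC(=O)CCc1ccccc1 | starting material
28 | (1R,4S,5S,9S)-4,8-dimethyl-1-[(2S)-1-[(2Z)-4-methyl-5-oxofuran-2(5H)-ylidene]propan-2-yl]spiro[4.5]dec-7-en-9-yl 3-phenylpropanoate | CC1=C/C(=C/[C@@H](C)[C@H]2CC[C@H](C)[C@@]23CC=C(C)[C@@H](OC(=O)CCc2ccccc2)C3)OC1=O | target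

**Step count**

Total: 14 steps. Longest linear sequence: 12 steps (steps 1–10, 13, 14); steps 11 and 12 make the iodo acid on a side branch.

**Steps most likely to fail**

Step 4. What may go wrong: poor facial selectivity in the first conjugate addition at the exocyclic enolate carbon (the directing side chain is a free rotor), or γ- instead of α'-deprotonation of the hindered enone. The fallback sets out from 2 and comes back at 11. The quaternary carbon would be made on the rigid bicyclic lactone, whose enolate should be attacked on the convex face, cis to H-4a, which is the same sense as required. LiN(i-Pr)2 and then phenyl vinyl sulfone 7 should give the 7a-[2-(phenylsulfonyl)ethyl] lactone F1. Weinreb aminolysis (MeNH(OMe)·HCl, AlMe3) would open it to the hydroxy Weinreb amide F2, and silylation (TBSCl, imidazole) would give the silyl ether amide F3. Two equivalents of (E)-prop-1-enyllithium 4 (the first deprotonates the sulfone) would give the sulfonylethyl enone F4. LiN(i-Pr)2 followed by PhNTf2 would then close the ring by intramolecular Michael addition of the sulfonyl carbanion and trap the enolate as 11.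

Step 6. What may go wrong: incomplete oxygen transfer to the hindered α-sulfonyl carbanion, or proton return to give back 12. The fallback sets out from 6 and comes back at 15. The carbonyl would be carried at the sulfoxide level and released by a Pummerer reaction instead of an oxygen transfer to a carbanion. The annulation of step 4 run with phenyl vinyl sulfoxide should give the sulfinyl enol triflate F5, and the formate reduction of step 5 would give the alkenyl sulfoxide F6. Trifluoroacetic anhydride and 2,6-lutidine would give the α-trifluoroacetoxy sulfide F7; aqueous NaHCO3 would hydrolyse it to the ketone, and DBU would move the double bond into conjugation to give 15.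

Step 10. What may go wrong: poor facial selectivity of the hydride addition, which the later inversion cannot correct, or SN2' leakage in that inversion. The fallback sets out from 18 and comes back at 28. Reagent control would replace substrate control: (R)-2-methyl-CBS-oxazaborolidine (cat.) with BH3·SMe2 should give the (9S)-alkynyl alcohol F8 directly (alkenyl branch as the large group). The coupling–lactonization of step 13 with 24 would give the (9S)-butenolide alcohol F9, and Steglich esterification with 3-phenylpropanoic acid 27 (DCC, DMAP), which retains configuration, would give 28.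

**Further compounds**

F1 | step 4 | (4S,4aR,7S,7aR)-4,7-dimethyl-7a-[2-(phenylsulfonyl)ethyl]hexahydrocyclopenta[c]pyran-1(3H)-one | O=C1OC[C@@H](C)[C@H]2CC[C@H](C)[C@@]12CCS(=O)(=O)c1ccccc1
F2 | step 4 | (1R,2R,5S)-2-[(2S)-1-hydroxypropan-2-yl]-N-methoxy-N,5-dimethyl-1-[2-(phenylsulfonyl)ethyl]cyclopentane-1-carboxamide | OC[C@@H](C)[C@H]2CC[C@H](C)[C@@]2(CCS(=O)(=O)c1ccccc1)C(=O)N(C)OC
F3 | step 4 | tert-butyldimethylsilyl ether of F2 | CC(C)(C)[Si](C)(C)OC[C@@H](C)[C@H]2CC[C@H](C)[C@@]2(CCS(=O)(=O)c1ccccc1)C(=O)N(C)OC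
F4 | step 4 | (2E)-1-[(1R,2R,5S)-2-[(2S)-1-(tert-butyldimethylsilyloxy)propan-2-yl]-5-methyl-1-[2-(phenylsulfonyl)ethyl]cyclopentyl]but-2-en-1-one | CC(C)(C)[Si](C)(C)OC[C@@H](C)[C@H]2CC[C@H](C)[C@@]2(CCS(=O)(=O)c1ccccc1)C(=O)/C=C/C
F5 | step 6 | (1R,4S,5R)-1-[(2S)-1-(tert-butyldimethylsilyloxy)propan-2-yl]-4,8-dimethyl-9-(phenylsulfinyl)spiro[4.5]dec-6-en-6-yl trifluoromethanesulfonate (mixture at C8, C9 and sulfur) | CC(C)(C)[Si](C)(C)OC[C@@H](C)[C@H]2CC[C@H](C)[C@@]23C(OS(=O)(=O)C(F)(F)F)=CC(C)C(S(=O)c4ccccc4)C3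
F6 | step 6 | tert-butyldimethyl{(2S)-2-[(1R,4S,5S)-4,8-dimethyl-9-(phenylsulfinyl)spiro[4.5]dec-6-en-1-yl]propoxy}silane (mixture at C8, C9 and sulfur) | CC(C)(C)[Si](C)(C)OC[C@@H](C)[C@H]2CC[C@H](C)[C@@]23C=CC(C)C(S(=O)c4ccccc4)C3
F7 | step 6 | (1R,4S,5S)-1-[(2S)-1-(tert-butyldimethylsilyloxy)propan-2-yl]-4,8-dimethyl-9-(phenylsulfanyl)spiro[4.5]dec-6-en-9-yl trifluoroacetate (mixture at C8 and C9) | CC(C)(C)[Si](C)(C)OC[C@@H](C)[C@H]2CC[C@H](C)[C@@]23C=CC(C)C(OC(=O)C(F)(F)F)(Sc4ccccc4)C3
F8 | step 10 | (1R,4S,5S,9S)-1-[(2S)-but-3-yn-2-yl]-4,8-dimethylspiro[4.5]dec-7-en-9-ol | C#C[C@@H](C)[C@H]2CC[C@H](C)[C@@]23CC=C(C)[C@@H](O)C3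
F9 | step 10 | (5Z)-5-[(2S)-2-[(1R,4S,5S,9S)-9-hydroxy-4,8-dimethylspiro[4.5]dec-7-en-1-yl]propylidene]-3-methylfuran-2(5H)-one | CC1=C/C(=C/[C@@H](C)[C@H]2CC[C@H](C)[C@@]23CC=C(C)[C@@H](O)C3)OC1=O
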